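**Retrosynthetic overview**
- The strategy rests on the para-alkoxyphenol ring of the chromanol (C4a, C5, C6, C7, C8, C8a; O1 on C8a, OH on C6, CHO on C5, CH3 on C8). This is the substitution pattern that an alkoxy(alkenyl)carbene, CO and an alkyne give in a Dötz benzannulation.
- C4a–C8a, C5–C6 and C6–C7 are cut together. This leads back to a pentacarbonylchromium isopropenylcarbene whose alkoxy group is the C2 tertiary oxygen, carrying a CH2CH2C≡C–CH(OEt)2 arm.
- The carbene C–O bond is cut to an acyl chromate (from 2-bromopropene and Cr(CO)6) and the (R)-tertiary alcohol 9.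
- Alcohol 9 comes from lithiated propiolaldehyde diethyl acetal and the tosylate of (3R)-diol 3, itself made from geranylgeraniol by Sharpless epoxidation (sets C2) and C2-selective hydride opening.
- Ring order: the dihydropyran ring closes first (alkyne insertion) and the benzene ring second (electrocyclisation), in one operation; acetal hydrolysis then frees the C5 aldehyde.

Key step: step 9

Remark on the chemistry: the target is 2R; the carbinol carbon stays R from diol 3 to the target, because the CH2CH2X arm outranks the trienyl chain in every compound and no bond to this carbon is broken after step 1.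

**Step 1**
Reactants: 1 (2E,6E,10E)-geranylgeraniol
Product: 2 [(2R,3R)-3-methyl-3-[(3E,7E)-4,8,12-trimethyltrideca-3,7,11-trien-1-yl]oxiran-2-yl]methanol
Conditions: Ti(OiPr)4 (10 mol %), D-(−)-diethyl tartrate (12 mol %), t-BuOOH (2 equiv), 4 Å MS, CH2Cl2, −20 °C
Reagents that add atoms: tert-butyl hydroperoxide, CC(C)(C)OO
Why: Sharpless asymmetric epoxidation touches only the allylic alcohol double bond, and D-(−)-tartrate, the enantiomer that converts geraniol into (2R,3R)-epoxygeraniol, should set C2 and C3 as R,R by reagent control, C3 being the future C2 of the chroman.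

**Step 2**
Reactants: 2 (2R,3R)-2,3-epoxygeranylgeraniol
Product: 3 (3R,6E,10E)-3,7,11,15-tetramethylhexadeca-6,10,14-triene-1,3-diol
Conditions: NaAlH2(OCH2CH2OCH3)2, THF, 0 °C to rt; aq. potassium sodium tartrate
Reagents that add atoms: none
Why: Hydroxyl-directed hydride delivery to C2 of a 2,3-epoxy alcohol (here also the less hindered epoxide carbon) should give the 1,3-diol; the C3–O bond is not broken, so the tertiary carbinol keeps its configuration.

**Step 3**
Reactants: 3 (3R)-1,3-diol
Product: 4 (3R,6E,10E)-3-hydroxy-3,7,11,15-tetramethylhexadeca-6,10,14-trien-1-yl 4-methylbenzenesulfonate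
Conditions: TsCl (1.1 equiv), Et3N, DMAP (cat.), CH2Cl2, 0 °C
Reagents that add atoms: 4-methylbenzenesulfonyl chloride, Cc1ccc(cc1)S(Cl)(=O)=O
Why: Sulfonylation discriminates sharply between a primary and a tertiary hydroxyl, so only O1 should react.

**Step 4**
Reactants: 4 hydroxy tosylate
Product: 5 (3R,6E,10E)-3,7,11,15-tetramethyl-3-(triethylsilyloxy)hexadeca-6,10,14-trien-1-yl 4-methylbenzenesulfonate
Conditions: Et3SiOTf, 2,6-lutidine, CH2Cl2, −78 to 0 °C
Reagents that add atoms: triethylsilyl trifluoromethanesulfonate, CC[Si](CC)(CC)OS(=O)(=O)C(F)(F)F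
Why: Silyl triflate silylation of a tertiary alcohol is standard and masks the hydroxyl that would otherwise close an oxetane onto the tosylate under the basic conditions of step 5.

**Step 5**
Reactants: 5 silyl ether tosylate; 6 propiolaldehyde diethyl acetal (3,3-diethoxyprop-1-yne)
Product: 8 (6R,9E,13E)-1,1-diethoxy-6,10,14,18-tetramethyl-6-(triethylsilyloxy)nonadeca-9,13,17-trien-2-yne, via lithium acetylide 7 (not isolated)
Conditions: 6, n-BuLi, THF, −78 °C; then 5, DMPU, −78 °C to rt
Reagents that add atoms: none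
Why: SN2 alkylation of a lithium acetylide by an unbranched primary tosylate in a dipolar cosolvent; acetal and silyl ether are inert to the base and the stereocentre is two carbons away from the reacting centre.

**Step 6**
Reactants: 8 silyl-protected alkynyl acetal
Product: 9 (6R,9E,13E)-1,1-diethoxy-6,10,14,18-tetramethylnonadeca-9,13,17-trien-2-yn-6-ol
Conditions: Bu4NF, THF, rt
Reagents that add atoms: none
Why: Fluoride cleaves the Si–O bond and frees the tertiary alcohol without touching acetal, alkyne or alkenes.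

**Step 7**
Reactants: 10 2-bromopropene; 11 chromium hexacarbonyl
Product: 14 tetramethylammonium pentacarbonyl(2-methyl-1-oxidoprop-2-en-1-ylidene)chromate, via isopropenyllithium 12 (not isolated), via lithium acylchromate 13 (not isolated)
Conditions: 10, t-BuLi (2 equiv), Et2O, −78 °C; Cr(CO)6, Et2O, −78 °C to rt; then Me4NBr, H2O
Reagents that add atoms: tetramethylammonium bromide, C[N+](C)(C)C.[Br-]
Why: Classical Fischer route to an acyl metalate: bromine–lithium exchange gives the alkenyllithium, which adds to a CO ligand of Cr(CO)6, and cation exchange gives the storable ammonium salt.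

**Step 8**
Reactants: 14 tetramethylammonium acylchromate; 9 tertiary alcohol
Product: 17 pentacarbonyl[{[(6R,9E,13E)-1,1-diethoxy-6,10,14,18-tetramethylnonadeca-9,13,17-trien-2-yn-6-yl]oxy}(prop-1-en-2-yl)methylidene]chromium, via pivaloyloxycarbene complex 15 (not isolated), via lithium alkoxide 16 (not isolated)
Conditions: 14 (3 equiv), t-BuCOCl, CH2Cl2, −40 °C; 9, n-BuLi (1.0 equiv), THF, −78 °C; alkoxide added to 15 at −78 °C, then to −20 °C; pH 7 buffer, cold neutral alumina
Reagents that add atoms: none
Why: Proposed new method: the acyloxycarbene carbon is the carbene counterpart of a mixed-anhydride carbonyl, so a pre-formed tertiary lithium alkoxide should add to it at low temperature and expel pivalate (as tertiary alkoxides acylate with acid chlorides), the pivaloyl carbonyl being shielded by its tert-butyl group and 1,2-addition–elimination being irreversible whereas attack at the isopropenyl CH2 is not productive; the closest known reaction type is alcoholysis of acyloxy(alkenyl)carbene chromium complexes by primary and hindered secondary alcohols, together with alkoxide addition and exchange at the carbene carbon of alkoxycarbene complexes, and the carbinol carbon is not involved and stays R.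

**Step 9**
Reactants: 17 tethered carbene complex
Product: 19 (2R)-5-(diethoxymethyl)-2,8-dimethyl-2-[(3E,7E)-4,8,12-trimethyltrideca-3,7,11-trien-1-yl]-3,4-dihydro-2H-chromen-6-ol, via chromium tricarbonyl arene complex 18 (not isolated)
Conditions: THF (0.005 M, degassed), 55 °C, argon; then air, daylight, Et2O, rt
Reagents that add atoms: none
Why: Thermal loss of one cis-CO from zerovalent chromium lets the tethered alkyne bind and insert into the Cr=C bond with its proximal carbon joining the carbene carbon (C4a–C8a); CO insertion then gives a chromium-bound dienylketene (C5–C6), and 6π-electrocyclisation (C6–C7) with enolisation gives the phenol as its Cr(CO)3 complex, which air strips to the free arene. This is the Dötz benzannulation in its known intramolecular form with the alkyne hung on the carbene oxygen. The dihydropyran ring closes in the insertion event as a 6-exo-dig closure onto the alkyne (C2, C3 and C4 are the tether), and the benzene ring closes by disrotatory 6π-electrocyclisation of the dienylketene. No stereocentre is formed, and C2 is a spectator that stays R because none of its four bonds is touched. The isopropenyl group supplies C8 with its methyl and C7 with its hydrogen, and the distal alkyne carbon becomes C5 with the masked aldehyde next to the new hydroxyl. The step needs three selectivities: insertion regiochemistry, which the three-carbon tether enforces whatever the size of the acetal group; phenol formation over furan, cyclobutenone or five-ring products, which an alkenyl carbene favours; and intra- over intermolecular reaction, which high dilution and the fully substituted carbinol carbon should secure.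

**Step 10**
Reactants: 19 acetal chromanol
Product: 20 (2R)-6-hydroxy-2,8-dimethyl-2-[(3E,7E)-4,8,12-trimethyltrideca-3,7,11-trien-1-yl]-3,4-dihydro-2H-chromene-5-carbaldehyde (target)
Conditions: PPTS (cat.), acetone/H2O, rt
Reagents that add atoms: water, O
Why: Acid-catalysed hydrolysis of an electron-rich aryl acetal is fast under conditions mild enough to spare the chroman ether and the trisubstituted alkenes; C2 is not involved.

**Compound list**
1 | (2E,6E,10E)-geranylgeraniol | CC(C)=CCC/C(C)=C/CC/C(C)=C/CC/C(C)=C/CO | starting material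
2 | (2R,3R)-2,3-epoxygeranylgeraniol | CC(C)=CCC/C(C)=C/CC/C(C)=C/CC[C@@]1(C)O[C@@H]1CO | intermediate
3 | (3R,6E,10E)-3,7,11,15-tetramethylhexadeca-6,10,14-triene-1,3-diol | CC(C)=CCC/C(C)=C/CC/C(C)=C/CC[C@](C)(CCO)O | intermediate
4 | (3R,6E,10E)-3-hydroxy-3,7,11,15-tetramethylhexadeca-6,10,14-trien-1-yl 4-methylbenzenesulfonate | CC(C)=CCC/C(C)=C/CC/C(C)=C/CC[C@](C)(CCOS(=O)(=O)c1ccc(C)cc1)O | intermediate
5 | (3R,6E,10E)-3,7,11,15-tetramethyl-3-(triethylsilyloxy)hexadeca-6,10,14-trien-1-yl 4-methylbenzenesulfonate | CC(C)=CCC/C(C)=C/CC/C(C)=C/CC[C@](C)(CCOS(=O)(=O)c1ccc(C)cc1)O[Si](CC)(CC)CC | intermediate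
6 | propiolaldehyde diethyl acetal (3,3-diethoxyprop-1-yne) | C#CC(OCC)OCC | starting material
7 | lithium 3,3-diethoxyprop-1-yn-1-ide | [Li]C#CC(OCC)OCC | intermediate
8 | (6R,9E,13E)-1,1-diethoxy-6,10,14,18-tetramethyl-6-(triethylsilyloxy)nonadeca-9,13,17-trien-2-yne | CC(C)=CCC/C(C)=C/CC/C(C)=C/CC[C@](C)(CCC#CC(OCC)OCC)O[Si](CC)(CC)CC | intermediate
9 | (6R,9E,13E)-1,1-diethoxy-6,10,14,18-tetramethylnonadeca-9,13,17-trien-2-yn-6-ol | CC(C)=CCC/C(C)=C/CC/C(C)=C/CC[C@](C)(CCC#CC(OCC)OCC)O | intermediate
10 | 2-bromopropene | CC(Br)=C | starting material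
11 | chromium hexacarbonyl | O=C=[Cr](=C=O)(=C=O)(=C=O)(=C=O)=C=O | starting material
12 | isopropenyllithium | [Li]C(C)=C | intermediate
13 | lithium pentacarbonyl(2-methyl-1-oxidoprop-2-en-1-ylidene)chromate | [Li+].[O-]C(C(C)=C)=[Cr](=C=O)(=C=O)(=C=O)(=C=O)=C=O | intermediate
14 | tetramethylammonium pentacarbonyl(2-methyl-1-oxidoprop-2-en-1-ylidene)chromate | C[N+](C)(C)C.[O-]C(C(C)=C)=[Cr](=C=O)(=C=O)(=C=O)(=C=O)=C=O | intermediate
15 | pentacarbonyl[(2,2-dimethylpropanoyloxy)(prop-1-en-2-yl)methylidene]chromium | CC(=C)C(OC(=O)C(C)(C)C)=[Cr](=C=O)(=C=O)(=C=O)(=C=O)=C=O | intermediate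
16 | lithium (6R,9E,13E)-1,1-diethoxy-6,10,14,18-tetramethylnonadeca-9,13,17-trien-2-yn-6-olate | CC(C)=CCC/C(C)=C/CC/C(C)=C/CC[C@](C)(CCC#CC(OCC)OCC)[O-].[Li+] | intermediate
17 | pentacarbonyl[{[(6R,9E,13E)-1,1-diethoxy-6,10,14,18-tetramethylnonadeca-9,13,17-trien-2-yn-6-yl]oxy}(prop-1-en-2-yl)methylidene]chromium | CC(C)=CCC/C(C)=C/CC/C(C)=C/CC[C@](C)(CCC#CC(OCC)OCC)OC(C(C)=C)=[Cr](=C=O)(=C=O)(=C=O)(=C=O)=C=O | intermediate
18 | tricarbonylchromium complex of 19 (Cr bound η6 to the benzene ring; written as two fragments) | CC(C)=CCC/C(C)=C/CC/C(C)=C/CC[C@]1(C)CCc2c(C(OCC)OCC)c(O)cc(C)c2O1.O=C=[Cr](=C=O)=C=O | intermediate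
19 | (2R)-5-(diethoxymethyl)-2,8-dimethyl-2-[(3E,7E)-4,8,12-trimethyltrideca-3,7,11-trien-1-yl]-3,4-dihydro-2H-chromen-6-ol | CC(C)=CCC/C(C)=C/CC/C(C)=C/CC[C@]1(C)CCc2c(C(OCC)OCC)c(O)cc(C)c2O1 | intermediate
20 | (2R)-6-hydroxy-2,8-dimethyl-2-[(3E,7E)-4,8,12-trimethyltrideca-3,7,11-trien-1-yl]-3,4-dihydro-2H-chromene-5-carbaldehyde | CC(C)=CCC/C(C)=C/CC/C(C)=C/CC[C@]1(C)CCc2c(C=O)c(O)cc(C)c2O1 | target

**Step count**
Total steps: 10. Longest linear sequence: 9 (steps 1–6, 8, 9, 10); step 7 is a one-step side branch.

**Steps most likely to fail**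

1. Step 8 (bears the label). The hindered alkoxide may add to the carbene carbon more slowly than the acyloxycarbene decays, or may be diverted to the terminal CH2 of the isopropenyl group, so that the carbene ether does not form. The fallback uses known chemistry only, sets out from alcohol 9 and salt 14, and comes back at 19.
   - O-Methylation of 14 with MeOTf gives pentacarbonyl[methoxy(isopropenyl)carbene]chromium F1.
   - Intermolecular Dötz benzannulation of F1 with the internal alkyne of 9 (THF, 50 °C) should put the branched acetal carbon next to the new hydroxyl, where the larger alkyne substituent normally goes. It gives the tricarbonylchromium complex of the methoxyphenol F2, and air frees 2-(diethoxymethyl)-3-[(3R)-3-hydroxyalkyl]-4-methoxy-5-methylphenol F3.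
   - PhI(OAc)2 in MeCN at 0 °C dearomatises F3; the tertiary hydroxyl traps C8a and closes the pyran ring as the 8a-methoxy-6-chromenone ketal F4.
   - Ascorbic acid reduces F4, as it reduces 8a-alkoxytocopherones to tocopherols, with loss of methanol, and gives 19. The C2–O bond is never broken, so the configuration is kept.

2. Step 9 (key step). Intermolecular alkyne insertion, ionisation of the tertiary alkoxy group at 55 °C, or diversion of the vinylcarbene to non-phenolic products may outrun the tethered benzannulation. The fallback sets out from tosylate 5 and comes back at target 20; it builds the arene with a terminal alkyne, whose regiochemistry is dependable, and closes the pyran ring afterwards.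
   - LiC≡CH·H2NCH2CH2NH2 in DMSO alkylates 5 to the terminal alkyne F5.
   - Benzannulation of F5 with pentacarbonyl[methoxy((E)-prop-1-enyl)carbene]chromium F6 (made as in step 7 from (E)-1-bromopropene, with O-methylation in place of cation exchange) gives the tricarbonylchromium complex of the phenol F7. Air frees 4-methoxy-2-methyl-6-alkylphenol F8, with the side chain ortho to the hydroxyl.
   - (NH4)2Ce(NO3)6 in aqueous MeCN at 0 °C oxidises F8 to the 2-methyl-6-alkyl-1,4-benzoquinone F9 with loss of methanol.
   - Na2S2O4 gives the hydroquinone F10. Catalytic p-TsOH then removes the silyl group and closes the ring by dehydration, a closure reported in the tocopherol series to keep the carbinol configuration (the ee would be checked), giving (2R)-δ-tocotrienol F11.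
   - ortho-Formylation with MgCl2, Et3N and paraformaldehyde in MeCN at C5, the more reactive free ortho position of δ-tocols, gives 20.

3. Step 5. E2 elimination of the tosylate, or slow substitution by the inductively deactivated acetylide, may erode the coupling. The fallback sets out from hydroxy tosylate 4 and comes back at alcohol 9, skipping protection.
   - KOt-Bu in THF closes 4 to (2R)-2-methyl-2-[(3E,7E)-4,8,12-trimethyltrideca-3,7,11-trien-1-yl]oxetane F12.
   - Lithium acetylide 7 with BF3·OEt2 in THF at −78 °C opens F12 at its CH2–O carbon and gives 9 directly, the quaternary carbon being untouched.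

**Further compounds**
F1 | step 8 | pentacarbonyl[methoxy(prop-1-en-2-yl)methylidene]chromium | COC(C(C)=C)=[Cr](=C=O)(=C=O)(=C=O)(=C=O)=C=O
F2 | step 8 | tricarbonylchromium complex of F3 (Cr bound η6 to the benzene ring; written as two fragments) | CC(C)=CCC/C(C)=C/CC/C(C)=C/CC[C@](C)(CCc1c(C(OCC)OCC)c(O)cc(C)c1OC)O.O=C=[Cr](=C=O)=C=O
F3 | step 8 | 2-(diethoxymethyl)-3-[(3R,6E,10E)-3-hydroxy-3,7,11,15-tetramethylhexadeca-6,10,14-trien-1-yl]-4-methoxy-5-methylphenol | CC(C)=CCC/C(C)=C/CC/C(C)=C/CC[C@](C)(CCc1c(C(OCC)OCC)c(O)cc(C)c1OC)O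
F4 | step 8 | (2R)-5-(diethoxymethyl)-8a-methoxy-2,8-dimethyl-2-[(3E,7E)-4,8,12-trimethyltrideca-3,7,11-trien-1-yl]-2,3,4,8a-tetrahydro-6H-chromen-6-one (both C8a epimers) | CC(C)=CCC/C(C)=C/CC/C(C)=C/CC[C@]1(C)CCC2=C(C(OCC)OCC)C(=O)C=C(C)C2(OC)O1
F5 | step 9 | triethyl{[(5R,8E,12E)-5,9,13,17-tetramethyloctadeca-8,12,16-trien-1-yn-5-yl]oxy}silane | CC(C)=CCC/C(C)=C/CC/C(C)=C/CC[C@](C)(CCC#C)O[Si](CC)(CC)CC
F6 | step 9 | pentacarbonyl[methoxy((1E)-prop-1-en-1-yl)methylidene]chromium | COC(/C=C/C)=[Cr](=C=O)(=C=O)(=C=O)(=C=O)=C=O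
F7 | step 9 | tricarbonylchromium complex of F8 (Cr bound η6 to the benzene ring; written as two fragments) | CC(C)=CCC/C(C)=C/CC/C(C)=C/CC[C@](C)(CCc1cc(OC)cc(C)c1O)O[Si](CC)(CC)CC.O=C=[Cr](=C=O)=C=O
F8 | step 9 | 4-methoxy-2-methyl-6-[(3R,6E,10E)-3,7,11,15-tetramethyl-3-(triethylsilyloxy)hexadeca-6,10,14-trien-1-yl]phenol | CC(C)=CCC/C(C)=C/CC/C(C)=C/CC[C@](C)(CCc1cc(OC)cc(C)c1O)O[Si](CC)(CC)CC
F9 | step 9 | 2-methyl-6-[(3R,6E,10E)-3,7,11,15-tetramethyl-3-(triethylsilyloxy)hexadeca-6,10,14-trien-1-yl]cyclohexa-2,5-diene-1,4-dione | CC(C)=CCC/C(C)=C/CC/C(C)=C/CC[C@](C)(CCC1=CC(=O)C=C(C)C1=O)O[Si](CC)(CC)CC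
F10 | step 9 | 2-methyl-6-[(3R,6E,10E)-3,7,11,15-tetramethyl-3-(triethylsilyloxy)hexadeca-6,10,14-trien-1-yl]benzene-1,4-diol | CC(C)=CCC/C(C)=C/CC/C(C)=C/CC[C@](C)(CCc1cc(O)cc(C)c1O)O[Si](CC)(CC)CC
F11 | step 9 | (2R)-δ-tocotrienol, (2R)-2,8-dimethyl-2-[(3E,7E)-4,8,12-trimethyltrideca-3,7,11-trien-1-yl]-3,4-dihydro-2H-chromen-6-ol | CC(C)=CCC/C(C)=C/CC/C(C)=C/CC[C@]1(C)CCc2cc(O)cc(C)c2O1
F12 | step 5 | (2R)-2-methyl-2-[(3E,7E)-4,8,12-trimethyltrideca-3,7,11-trien-1-yl]oxetane | CC(C)=CCC/C(C)=C/CC/C(C)=C/CC[C@]1(C)CCO1
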